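**Strategy.** The route rests on cutting the C2–C3 bond of the pyran ring (ring B) and treating C2, the only sp3 carbon on O1, as a former tertiary C–H of an aryl sec-alkyl ether. The key step, a dirhodium-catalysed carbenoid 1,6-C–H insertion, closes ring B and creates the 2R quaternary centre in one operation with retention; C4 serves as a temporary carbonyl that carries the diazo group. The precursor is an open diazomethyl aryl ketone whose ortho oxygen bears the (R)-configured C18 chain, made from 2,5-dimethylhydroquinone and natural phytol (ozonolysis, enzymatic reduction, Mitsunobu inversion). Hydrogenolysis then removes the C4 oxygen and the benzyl group.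

Key step: step 7

Remark: commercial natural-source phytol is taken as the (7R,11R) stereoisomer; its E/Z composition does not matter because the C=C bond is cleaved in step 3.
Remark: chroman numbering (O1, C2, C3, C4, C4a, C5–C8, C8a) is used; ring A is the arene and ring B the pyran ring.

**Step 1**
Reactants: 1 2,5-dimethylhydroquinone
Product: 2 1-(2,5-dihydroxy-3,6-dimethylphenyl)ethan-1-one
Conditions: AcOH, BF3·OEt2, 100 °C; aq. work-up
Reagents that add atoms: acetic acid, CC(=O)O
Why: Friedel–Crafts (Nencki-type) C-acylation of the electron-rich hydroquinone, whose two free ring positions are equivalent, should stop after one acetyl group because that group deactivates the ring.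

**Step 2**
Reactants: 2 1-(2,5-dihydroxy-3,6-dimethylphenyl)ethan-1-one
Product: 3 1-[3-(benzyloxy)-6-hydroxy-2,5-dimethylphenyl]ethan-1-one
Conditions: BnBr (1.05 equiv), K2CO3, acetone, reflux, N2
Reagents that add atoms: benzyl bromide, BrCc1ccccc1
Why: Williamson etherification should take the free hydroxyl, because the hydroxyl next to the acetyl group is tied up in an intramolecular hydrogen bond and flanked by a methyl group.

**Step 3**
Reactants: 4 (E)-(7R,11R)-phytol
Product: 6 (6R,10R)-6,10,14-trimethylpentadecan-2-one, via secondary ozonide 5 (not isolated)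
Conditions: O3, CH2Cl2, −78 °C; then Me2S, −78 °C to rt
Reagents that add atoms: ozone, [O-][O+]=O
Why: Ozonolysis with reductive work-up cleaves the only C=C bond of 4 and leaves the two remote stereocentres untouched as C6 and C10 of the methyl ketone.

**Step 4**
Reactants: 6 (6R,10R)-6,10,14-trimethylpentadecan-2-one
Product: 7 (2S,6R,10R)-6,10,14-trimethylpentadecan-2-ol
Conditions: (S)-selective alcohol dehydrogenase ADH-A (Rhodococcus ruber), NAD+ (cat.), iPrOH/phosphate buffer pH 7.5, 30 °C
Reagents that add atoms: none
Why: Enzymatic asymmetric ketone reduction (hydride from NADH to the Re face of the methyl ketone, iPrOH as terminal reductant) should set the 2S carbinol centre under catalyst control, independent of the remote 6R and 10R centres.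

**Step 5**
Reactants: 3 1-[3-(benzyloxy)-6-hydroxy-2,5-dimethylphenyl]ethan-1-one; 7 (2S,6R,10R)-6,10,14-trimethylpentadecan-2-ol
Product: 8 1-[3-(benzyloxy)-2,5-dimethyl-6-{[(2R,6R,10R)-6,10,14-trimethylpentadecan-2-yl]oxy}phenyl]ethan-1-one
Conditions: PPh3, DIAD, toluene, 0 °C to rt
Reagents that add atoms: none
Why: In the Mitsunobu reaction the phenol, acidified by its ortho acyl group, displaces the oxyphosphonium derivative of 7 in an SN2 step with inversion, so the 2S alcohol should become the 2R aryl ether.

**Step 6**
Reactants: 8 1-[3-(benzyloxy)-2,5-dimethyl-6-{[(2R,6R,10R)-6,10,14-trimethylpentadecan-2-yl]oxy}phenyl]ethan-1-one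
Product: 10 1-[3-(benzyloxy)-2,5-dimethyl-6-{[(2R,6R,10R)-6,10,14-trimethylpentadecan-2-yl]oxy}phenyl]-2-diazoethan-1-one, via trifluoroacetyl diketone 9 (not isolated)
Conditions: LiN(SiMe3)2, THF, −78 °C, then CF3CO2CH2CF3; aq. HCl; crude 9, MsN3, Et3N, H2O, MeCN, rt
Reagents that add atoms: methanesulfonyl azide, CS(=O)(=O)N=[N+]=[N-]; 2,2,2-trifluoroethyl trifluoroacetate, O=C(OCC(F)(F)F)C(F)(F)F (its trifluoroacetyl group is carried only by 9)
Why: In this deacylative Regitz diazo transfer the only enolisable position of 8 (the acetyl CH3) is trifluoroacetylated through its lithium enolate and the 1,3-diketone then takes N2 from MsN3 with loss of the trifluoroacetyl group, while the non-acidic ether stereocentre is untouched.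

**Step 7**
Reactants: 10 1-[3-(benzyloxy)-2,5-dimethyl-6-{[(2R,6R,10R)-6,10,14-trimethylpentadecan-2-yl]oxy}phenyl]-2-diazoethan-1-one
Product: 11 (2R)-6-(benzyloxy)-2,5,8-trimethyl-2-[(4R,8R)-4,8,12-trimethyltridecyl]chroman-4-one
Conditions: Rh2(OAc)4 (1 mol %), CH2Cl2, 40 °C, slow addition of 10, high dilution
Reagents that add atoms: none
Why: Rh2(OAc)4 (dirhodium tetraacetate, divalent rhodium) expels N2 from 10 to give an electrophilic acyl carbenoid at the future C3, which inserts in a concerted three-centre transition state into the tertiary C–H of the ether carbon (future C2), the most hydridic C–H within reach because it is tertiary and bonded to oxygen. The closest known reaction type is the dirhodium-carboxylate-catalysed intramolecular C–H insertion of 2-alkoxyaryl diazomethyl ketones next to the ether oxygen, which gives chroman-4-ones. Ring B is closed in the 1,6-insertion mode through a six-membered transition state made of C3, C4, C4a, C8a, O1 and C2. The only new stereocentre, C2, is controlled by the substrate: carbenoid C–H insertion proceeds with retention, C3 taking the place of H, so the R ether centre of 10 should become the 2R quaternary centre. The step needs site selectivity for this C–H over attack at the ether oxygen (oxonium ylide, then Stevens shift to a benzofuranone), over insertion into the C–H bonds of the methyl group on the other ortho carbon, and over Buchner addition to ring A. The tertiary C–H on oxygen, the donor acetate ligands (less ylide-prone than perfluorinated ones), the fully substituted ortho positions that twist the acyl carbenoid towards the ether side chain, and slow addition secure it.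

**Step 8**
Reactants: 11 (2R)-6-(benzyloxy)-2,5,8-trimethyl-2-[(4R,8R)-4,8,12-trimethyltridecyl]chroman-4-one
Product: 14 (2R,4'R,8'R)-beta-tocopherol, via 4-oxo-beta-tocopherol 12 (not isolated), via chroman-4,6-diol 13 (not isolated)
Conditions: H2 (4 bar), 10% Pd/C, EtOAc/AcOH, HClO4 (cat.), rt
Reagents that add atoms: none
Why: Catalytic hydrogenolysis should cleave the benzyl ether and, under acid catalysis, reduce the aryl ketone through the benzylic alcohol (ionisation assisted by O1) to CH2, while C2 carries no hydrogen and none of its bonds is broken, so the 2R centre persists.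

**Compound list**
1 | 2,5-dimethylhydroquinone (2,5-dimethylbenzene-1,4-diol) | Cc1cc(O)c(C)cc1O | starting material
2 | 1-(2,5-dihydroxy-3,6-dimethylphenyl)ethan-1-one | CC(=O)c1c(O)c(C)cc(O)c1C | intermediate
3 | 1-[3-(benzyloxy)-6-hydroxy-2,5-dimethylphenyl]ethan-1-one (free OH ortho to the acetyl group) | CC(=O)c1c(O)c(C)cc(OCc2ccccc2)c1C | intermediate
4 | (E)-(7R,11R)-phytol, (2E,7R,11R)-3,7,11,15-tetramethylhexadec-2-en-1-ol | OC/C=C(\C)CCC[C@H](C)CCC[C@H](C)CCCC(C)C | starting material
5 | secondary ozonide of phytol, 1,2,4-trioxolane carrying CH2OH on one ring carbon and methyl plus the (4R,8R)-4,8,12-trimethyltridecyl chain on the other (mixture at the ring carbons) | CC1(CCC[C@H](C)CCC[C@H](C)CCCC(C)C)OOC(CO)O1 | intermediate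
6 | (6R,10R)-6,10,14-trimethylpentadecan-2-one | CC(=O)CCC[C@H](C)CCC[C@H](C)CCCC(C)C | intermediate
7 | (2S,6R,10R)-6,10,14-trimethylpentadecan-2-ol | C[C@H](O)CCC[C@H](C)CCC[C@H](C)CCCC(C)C | intermediate
8 | 1-[3-(benzyloxy)-2,5-dimethyl-6-{[(2R,6R,10R)-6,10,14-trimethylpentadecan-2-yl]oxy}phenyl]ethan-1-one | CC(=O)c1c(C)c(OCc2ccccc2)cc(C)c1O[C@H](C)CCC[C@H](C)CCC[C@H](C)CCCC(C)C | intermediate
9 | 1-[3-(benzyloxy)-2,5-dimethyl-6-{[(2R,6R,10R)-6,10,14-trimethylpentadecan-2-yl]oxy}phenyl]-4,4,4-trifluorobutane-1,3-dione | O=C(CC(=O)C(F)(F)F)c1c(C)c(OCc2ccccc2)cc(C)c1O[C@H](C)CCC[C@H](C)CCC[C@H](C)CCCC(C)C | intermediate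
10 | 1-[3-(benzyloxy)-2,5-dimethyl-6-{[(2R,6R,10R)-6,10,14-trimethylpentadecan-2-yl]oxy}phenyl]-2-diazoethan-1-one | [N-]=[N+]=CC(=O)c1c(C)c(OCc2ccccc2)cc(C)c1O[C@H](C)CCC[C@H](C)CCC[C@H](C)CCCC(C)C | intermediate
11 | (2R)-6-(benzyloxy)-2,5,8-trimethyl-2-[(4R,8R)-4,8,12-trimethyltridecyl]chroman-4-one | Cc1cc(OCc3ccccc3)c(C)c2c1O[C@](C)(CCC[C@H](C)CCC[C@H](C)CCCC(C)C)CC2=O | intermediate
12 | 4-oxo-beta-tocopherol, (2R)-6-hydroxy-2,5,8-trimethyl-2-[(4R,8R)-4,8,12-trimethyltridecyl]chroman-4-one | Cc1cc(O)c(C)c2c1O[C@](C)(CCC[C@H](C)CCC[C@H](C)CCCC(C)C)CC2=O | intermediate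
13 | (2R,4RS)-2,5,8-trimethyl-2-[(4R,8R)-4,8,12-trimethyltridecyl]chroman-4,6-diol | Cc1cc(O)c(C)c2c1O[C@](C)(CCC[C@H](C)CCC[C@H](C)CCCC(C)C)CC2O | intermediate
14 | (2R,4'R,8'R)-beta-tocopherol, (2R)-2,5,8-trimethyl-2-[(4R,8R)-4,8,12-trimethyltridecyl]chroman-6-ol | Cc1cc(O)c(C)c2c1O[C@](C)(CCC[C@H](C)CCC[C@H](C)CCCC(C)C)CC2 | target

**Total step count:** 8
**Longest linear sequence:** 6 steps (steps 1, 2, 5, 6, 7, 8 from 1; equally steps 3, 4, 5, 6, 7, 8 from 4)

**Steps most likely to fail**

Step 7. The carbenoid may be intercepted by the lone pair of the ether oxygen (oxonium ylide, then 1,2-shift of the sec-alkyl group with loss of configuration) or by ring A before it reaches the C–H bond. The fallback sets out from 3 and 6 and comes back at 11. A Kabbe condensation of phenolic ketone 3 with methyl ketone 6 (pyrrolidine, toluene, reflux, water separator) should build the chromanone by aldol condensation and oxa-Michael ring closure without any carbenoid. It would give 11 together with its C2 epimer, (2S)-6-(benzyloxy)-2,5,8-trimethyl-2-[(4R,8R)-4,8,12-trimethyltridecyl]chroman-4-one F1. The two diastereomers would be separated by preparative HPLC on a chiral stationary phase. Control of C2 is given up in this variant and recovered by the separation.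

Step 5. Displacement at the oxyphosphonium intermediate may be slow with the hindered, hydrogen-bonded phenol, so that elimination of the activated secondary alcohol or incomplete inversion takes over. The fallback sets out from 7 and comes back at 8. Alcohol 7 would be converted (MsCl, Et3N, CH2Cl2, 0 °C) into (2S,6R,10R)-6,10,14-trimethylpentadecan-2-yl methanesulfonate F2. F2 would then be displaced by the caesium phenoxide of 3 (Cs2CO3, DMF, 50 °C) in a Williamson SN2 reaction with inversion to give 8.

Step 8. Hydrogenation may stall at the hindered, vinylogous-ester-like C4 carbonyl after debenzylation, or acid may open the chromanone by a retro-oxa-Michael pathway and erode C2. The fallback sets out from 11 and comes back at 14. The carbonyl would first be reduced by hydride (NaBH4, MeOH/THF, 0 °C) to (2R,4RS)-6-(benzyloxy)-2,5,8-trimethyl-2-[(4R,8R)-4,8,12-trimethyltridecyl]chroman-4-ol F3, which can no longer ring-open. Hydrogenolysis of F3 (H2, 10% Pd/C, EtOH, trace HCl, rt) would then remove the benzylic C4 hydroxyl and the benzyl ether, through 13, to give 14.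

**Further compounds**
F1 | step 7 | (2S)-6-(benzyloxy)-2,5,8-trimethyl-2-[(4R,8R)-4,8,12-trimethyltridecyl]chroman-4-one | Cc1cc(OCc3ccccc3)c(C)c2c1O[C@@](C)(CCC[C@H](C)CCC[C@H](C)CCCC(C)C)CC2=O
F2 | step 5 | (2S,6R,10R)-6,10,14-trimethylpentadecan-2-yl methanesulfonate | C[C@H](OS(C)(=O)=O)CCC[C@H](C)CCC[C@H](C)CCCC(C)C
F3 | step 8 | (2R,4RS)-6-(benzyloxy)-2,5,8-trimethyl-2-[(4R,8R)-4,8,12-trimethyltridecyl]chroman-4-ol | Cc1cc(OCc3ccccc3)c(C)c2c1O[C@](C)(CCC[C@H](C)CCC[C@H](C)CCCC(C)C)CC2O
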